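The synthesis rests on breaking the O1–C2 bond of ring C. C2 is benzylic to ring B and para to the C4' oxygen. A free 4'-phenol flanked by the O3' and O5' ethers can therefore be oxidised to a para-quinone methide whose exocyclic carbon is C2. The ring A phenol oxygen O1 sits at the other end of a six-atom chain. A single oxidation forms O1–C2, closes ring C and sets C2 trans to C3. The precursor is an open-chain (R)-α-methoxy dihydrochalcone with both phenols free, benzyl ethers on O6 and O3' and a methyl ether on O5. It is joined from a ring A aryllithium and a ring B Weinreb amide whose C3 stereocentre comes from asymmetric hydrogenation.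

Key step: step 12

Numbering: flavonoid numbering (O1, C2, C3, C4, C4a, C5–C8, C8a; ring B primed) is used for all intermediates.

Assumption: the (R)-configured diphosphine is taken to give the (R)-acid, by analogy with the like-to-like sense of (Z)-α-alkoxycinnamic acids. The antipodal ligand is equally available if a test run shows the opposite sense.

Design note: ring A stays mirror-symmetric (O5 and O7 both methyl) until it is brominated, so no regiochemical question arises. The O5 methyl is the only methyl ether peri to the C4 carbonyl, so it can be removed selectively at the end.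

Step 1
Reactants: 1 syringaldehyde (4-hydroxy-3,5-dimethoxybenzaldehyde)
Product: 2 4-(benzyloxy)-3,5-dimethoxybenzaldehyde
Conditions: BnBr, K2CO3, DMF, 60 °C
Reagents that add atoms: benzyl bromide, BrCc1ccccc1
Why: Williamson ether synthesis on the acidic para-formyl phenol, which installs the benzyl group that masks the future O6 until the last step.

Step 2
Reactants: 2 4-(benzyloxy)-3,5-dimethoxybenzaldehyde
Product: 4 4-(benzyloxy)-3,5-dimethoxyphenol, via aryl formate 3 (not isolated)
Conditions: mCPBA, CH2Cl2, 0 °C to rt; then K2CO3 (cat.), MeOH, rt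
Reagents that add atoms: 3-chloroperoxybenzoic acid, OOC(=O)c1cccc(Cl)c1
Why: Baeyer–Villiger oxidation of an electron-rich benzaldehyde, in which the trialkoxyaryl group migrates in preference to hydride, followed by transesterification of the formate with methanol.

Step 3
Reactants: 4 4-(benzyloxy)-3,5-dimethoxyphenol
Product: 5 2-(benzyloxy)-1,3-dimethoxy-5-(methoxymethoxy)benzene
Conditions: MOMCl, K2CO3, acetone, 0 °C to rt
Reagents that add atoms: chloromethyl methyl ether, COCCl
Why: Williamson-type O-alkylation of the phenoxide gives a MOM ether that removes the oxidisable free phenol before bromination, tolerates and coordinates organolithiums, and later leaves together with the ring B MOM group.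

Step 4
Reactants: 5 2-(benzyloxy)-1,3-dimethoxy-5-(methoxymethoxy)benzene
Product: 6 2-(benzyloxy)-4-bromo-1,3-dimethoxy-5-(methoxymethoxy)benzene
Conditions: NBS (1.0 equiv), MeCN, 0 °C, dark
Reagents that add atoms: N-bromosuccinimide, O=C1CCC(=O)N1Br
Why: Electrophilic aromatic bromination of a tetraalkoxybenzene whose two open positions are related by a mirror plane, so only one monobromide can form and the halogen marks the future C4a.

Step 5
Reactants: 7 3,4-dihydroxy-5-methoxybenzaldehyde (5-hydroxyvanillin)
Product: 8 3-hydroxy-5-methoxy-4-(methoxymethoxy)benzaldehyde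
Conditions: MOMCl (1.0 equiv), K2CO3 (1.0 equiv), acetone, 0 °C, argon
Reagents that add atoms: chloromethyl methyl ether, COCCl
Why: Regioselective Williamson-type alkylation, because the hydroxyl para to the formyl group is much the more acidic and one equivalent of base converts only that oxygen (the future O4') into the phenoxide.

Step 6
Reactants: 8 3-hydroxy-5-methoxy-4-(methoxymethoxy)benzaldehyde
Product: 9 3-(benzyloxy)-5-methoxy-4-(methoxymethoxy)benzaldehyde
Conditions: BnBr, K2CO3, DMF, rt to 50 °C
Reagents that add atoms: benzyl bromide, BrCc1ccccc1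
Why: Williamson ether synthesis on the only remaining phenol, which places the benzyl group on the future O3' so that no catechol is exposed to the later oxidant.

Step 7
Reactants: 9 3-(benzyloxy)-5-methoxy-4-(methoxymethoxy)benzaldehyde; 10 methyl methoxyacetate
Product: 12 (Z)-3-[3-(benzyloxy)-5-methoxy-4-(methoxymethoxy)phenyl]-2-methoxyprop-2-enoic acid, via methyl ester 11 (not isolated)
Conditions: NaOMe, THF, 0 °C to rt; then aq NaOH, 50 °C; then 1 M HCl to pH 3, 0 °C
Reagents that add atoms: sodium hydroxide, [Na+].[OH-]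
Why: Claisen-type aldol condensation of the ester enolate with a non-enolisable aldehyde, in which E1cB loss of hydroxide gives the more stable Z alkene (aryl trans to carboxyl), followed by saponification to an acid whose crystallisation should remove any E isomer.

Step 8
Reactants: 12 (Z)-3-[3-(benzyloxy)-5-methoxy-4-(methoxymethoxy)phenyl]-2-methoxyprop-2-enoic acid
Product: 13 (2R)-3-[3-(benzyloxy)-5-methoxy-4-(methoxymethoxy)phenyl]-2-methoxypropanoic acid
Conditions: H2 (40 bar), Ru(OAc)2[(R)-TMBTP] (0.5 mol %; TMBTP = 4,4'-bis(diphenylphosphanyl)-2,2',5,5'-tetramethyl-3,3'-bithiophene), MeOH, 40 °C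
Reagents that add atoms: none
Why: Carboxylate-directed asymmetric hydrogenation of a (Z)-α-alkoxycinnamic acid, in which the substrate binds ruthenium as its carboxylate, the atropisomeric diphosphine leaves one alkene face open and syn delivery of H2 sets the future C3 as R, while benzyl and MOM ethers are inert to this homogeneous catalyst.

Step 9
Reactants: 13 (2R)-3-[3-(benzyloxy)-5-methoxy-4-(methoxymethoxy)phenyl]-2-methoxypropanoic acid
Product: 15 (2R)-3-[3-(benzyloxy)-5-methoxy-4-(methoxymethoxy)phenyl]-N,2-dimethoxy-N-methylpropanamide, via acyl imidazolide 14 (not isolated)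
Conditions: CDI, CH2Cl2, rt; then MeNH(OMe)·HCl, rt
Reagents that add atoms: N,O-dimethylhydroxylamine hydrochloride, CNOC.Cl; 1,1'-carbonyldiimidazole, O=C(n1ccnc1)n1ccnc1 (its imidazolyl group stands in 14 only)
Why: Amide coupling through the acyl imidazolide, which stays close to neutral and offers an α-alkoxy acid no oxazolone pathway, so the stereocentre should be kept.

Step 10
Reactants: 6 2-(benzyloxy)-4-bromo-1,3-dimethoxy-5-(methoxymethoxy)benzene; 15 (2R)-3-[3-(benzyloxy)-5-methoxy-4-(methoxymethoxy)phenyl]-N,2-dimethoxy-N-methylpropanamide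
Product: 17 (2R)-1-[3-(benzyloxy)-2,4-dimethoxy-6-(methoxymethoxy)phenyl]-3-[3-(benzyloxy)-5-methoxy-4-(methoxymethoxy)phenyl]-2-methoxypropan-1-one, via aryllithium 16 (not isolated)
Conditions: 6, n-BuLi, THF, −78 °C; then 15, −78 to −30 °C; aq NH4Cl
Reagents that add atoms: n-butyllithium, [Li]CCCC (its lithium stands in 16 only; nothing of it stays in 17)
Why: Bromine–lithium exchange followed by Weinreb ketone synthesis, in which the chelated tetrahedral adduct lasts until the quench so that neither over-addition nor enolisation can touch C3, and which avoids an acylium ion that would close onto electron-rich ring B to give an indanone.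

Step 11
Reactants: 17 (2R)-1-[3-(benzyloxy)-2,4-dimethoxy-6-(methoxymethoxy)phenyl]-3-[3-(benzyloxy)-5-methoxy-4-(methoxymethoxy)phenyl]-2-methoxypropan-1-one
Product: 18 (2R)-1-[3-(benzyloxy)-6-hydroxy-2,4-dimethoxyphenyl]-3-[3-(benzyloxy)-4-hydroxy-5-methoxyphenyl]-2-methoxypropan-1-one
Conditions: conc. HCl (cat.), MeOH–THF, 40 °C
Reagents that add atoms: none
Why: Acid-catalysed acetal exchange (MOM cleavage) frees the O1 phenol and the 4'-phenol in one operation, leaves benzyl and methyl ethers alone, and is too mild to enolise the hindered α-methoxy ketone to a relevant extent.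

Step 12
Reactants: 18 (2R)-1-[3-(benzyloxy)-6-hydroxy-2,4-dimethoxyphenyl]-3-[3-(benzyloxy)-4-hydroxy-5-methoxyphenyl]-2-methoxypropan-1-one
Product: 20 (2R,3R)-6-(benzyloxy)-2-[3-(benzyloxy)-4-hydroxy-5-methoxyphenyl]-3,5,7-trimethoxychroman-4-one, via para-quinone methide 19 (not isolated)
Conditions: Ag2O (1.1 equiv, freshly prepared), 4 Å MS, CH2Cl2 (0.01 M), rt, dark
Reagents that add atoms: none
Why: Ag2O takes two electrons and two protons from the 2,6-dialkoxy-4-alkylphenol of ring B, whose blocked ortho positions rule out radical coupling, and gives para-quinone methide 19 with C2 as its exocyclic carbon, whereas the ring A phenol is deactivated by the acyl group and tied to the C4 carbonyl by a hydrogen bond, so it is not oxidised. O1 then adds to C2 in an intramolecular 1,6-oxa-conjugate addition driven by rearomatisation of ring B, which is the known behaviour of syringyl-type quinone methides towards oxygen nucleophiles and the same kind of oxidative closure that turns 2-hydroxy-1,3-diarylpropanes bearing a 4'-phenol into flavans. Ring C closes in the 6-exo-trig mode, since the C2=C1' bond that is consumed lies outside the new ring. C2 is controlled by C3: allylic 1,3-strain holds the C3–H bond in the plane of the quinone methide, so the acyl tether brings O1 to one face only, through a half-chair with the C3 methoxy group and the C2 aryl group both equatorial, which gives the trans (2R,3R) isomer. Ring closure must be faster than proton loss from C3 (which would lead to the achiral α-methoxychalcone) and faster than capture by water or by a second molecule, and this is served by the short tether, the neutral aprotic medium without soluble base, the sieves and the dilution. Only about one equivalent of oxidant is used because 20 is still a para-alkylphenol, although its benzylic aryloxy group makes it harder to oxidise than 18, and any reversible re-opening at C2 can only return to the more stable trans isomer.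

Step 13
Reactants: 20 (2R,3R)-6-(benzyloxy)-2-[3-(benzyloxy)-4-hydroxy-5-methoxyphenyl]-3,5,7-trimethoxychroman-4-one
Product: 21 (2R,3R)-6-(benzyloxy)-2-[3-(benzyloxy)-4,5-dimethoxyphenyl]-3,5,7-trimethoxychroman-4-one
Conditions: Me3SiCHN2, i-Pr2NEt, MeCN–MeOH (9:1), rt
Reagents that add atoms: (trimethylsilyl)diazomethane, C[Si](C)(C)C=[N+]=[N-] (its CH carbon becomes the new O-methyl carbon)
Why: O-methylation of a phenol by diazomethane released in the flask from Me3SiCHN2 and methanol, with only a hindered tertiary amine present, so that no phenoxide builds up to re-open ring C through the quinone methide and C3–H meets no strong base.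

Step 14
Reactants: 21 (2R,3R)-6-(benzyloxy)-2-[3-(benzyloxy)-4,5-dimethoxyphenyl]-3,5,7-trimethoxychroman-4-one
Product: 22 (2R,3R)-5,6-dihydroxy-2-(3-hydroxy-4,5-dimethoxyphenyl)-3,7-dimethoxychroman-4-one (CNP0075601.1)
Conditions: BCl3, pentamethylbenzene, CH2Cl2, −78 to 0 °C; then H2O
Reagents that add atoms: none
Why: Lewis-acid ether cleavage in which BCl3 with pentamethylbenzene as benzyl-cation trap removes both aryl benzyl ethers at low temperature, and boron chelated between the C4 carbonyl and O5 directs chloride to the peri 5-O-methyl group, leaving the 3-, 7-, 4'- and 5'-methyl ethers and both stereocentres as they are.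

Compound list
1 | syringaldehyde | COc1cc(C=O)cc(OC)c1O | starting material
2 | 4-(benzyloxy)-3,5-dimethoxybenzaldehyde | COc1cc(C=O)cc(OC)c1OCc1ccccc1 | intermediate
3 | 4-(benzyloxy)-3,5-dimethoxyphenyl formate | COc1cc(OC=O)cc(OC)c1OCc1ccccc1 | intermediate
4 | 4-(benzyloxy)-3,5-dimethoxyphenol | COc1cc(O)cc(OC)c1OCc1ccccc1 | intermediate
5 | 2-(benzyloxy)-1,3-dimethoxy-5-(methoxymethoxy)benzene | COCOc1cc(OC)c(OCc2ccccc2)c(OC)c1 | intermediate
6 | 2-(benzyloxy)-4-bromo-1,3-dimethoxy-5-(methoxymethoxy)benzene | COCOc1cc(OC)c(OCc2ccccc2)c(OC)c1Br | intermediate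
7 | 3,4-dihydroxy-5-methoxybenzaldehyde | COc1cc(C=O)cc(O)c1O | starting material
8 | 3-hydroxy-5-methoxy-4-(methoxymethoxy)benzaldehyde | COCOc1c(O)cc(C=O)cc1OC | intermediate
9 | 3-(benzyloxy)-5-methoxy-4-(methoxymethoxy)benzaldehyde | COCOc1c(OC)cc(C=O)cc1OCc1ccccc1 | intermediate
10 | methyl methoxyacetate | COCC(=O)OC | starting material
11 | methyl (Z)-3-[3-(benzyloxy)-5-methoxy-4-(methoxymethoxy)phenyl]-2-methoxyprop-2-enoate | COC(=O)/C(OC)=C/c1cc(OC)c(OCOC)c(OCc2ccccc2)c1 | intermediate
12 | (Z)-3-[3-(benzyloxy)-5-methoxy-4-(methoxymethoxy)phenyl]-2-methoxyprop-2-enoic acid | OC(=O)/C(OC)=C/c1cc(OC)c(OCOC)c(OCc2ccccc2)c1 | intermediate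
13 | (2R)-3-[3-(benzyloxy)-5-methoxy-4-(methoxymethoxy)phenyl]-2-methoxypropanoic acid | OC(=O)[C@H](OC)Cc1cc(OC)c(OCOC)c(OCc2ccccc2)c1 | intermediate
14 | (2R)-3-[3-(benzyloxy)-5-methoxy-4-(methoxymethoxy)phenyl]-1-(imidazol-1-yl)-2-methoxypropan-1-one | O=C([C@H](OC)Cc1cc(OC)c(OCOC)c(OCc2ccccc2)c1)n1ccnc1 | intermediate
15 | (2R)-3-[3-(benzyloxy)-5-methoxy-4-(methoxymethoxy)phenyl]-N,2-dimethoxy-N-methylpropanamide | CON(C)C(=O)[C@H](OC)Cc1cc(OC)c(OCOC)c(OCc2ccccc2)c1 | intermediate
16 | [3-(benzyloxy)-2,4-dimethoxy-6-(methoxymethoxy)phenyl]lithium | [Li]c1c(OCOC)cc(OC)c(OCc2ccccc2)c1OC | intermediate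
17 | (2R)-1-[3-(benzyloxy)-2,4-dimethoxy-6-(methoxymethoxy)phenyl]-3-[3-(benzyloxy)-5-methoxy-4-(methoxymethoxy)phenyl]-2-methoxypropan-1-one | COCOc1cc(OC)c(OCc2ccccc2)c(OC)c1C(=O)[C@H](OC)Cc1cc(OC)c(OCOC)c(OCc2ccccc2)c1 | intermediate
18 | (2R)-1-[3-(benzyloxy)-6-hydroxy-2,4-dimethoxyphenyl]-3-[3-(benzyloxy)-4-hydroxy-5-methoxyphenyl]-2-methoxypropan-1-one | COc1cc(O)c(c(OC)c1OCc1ccccc1)C(=O)[C@H](OC)Cc1cc(OCc2ccccc2)c(O)c(OC)c1 | intermediate
19 | 2-(benzyloxy)-4-{(2R)-3-[3-(benzyloxy)-6-hydroxy-2,4-dimethoxyphenyl]-2-methoxy-3-oxopropylidene}-6-methoxycyclohexa-2,5-dien-1-one (either geometry at the exocyclic alkene; both give the same product) | COc1cc(O)c(c(OC)c1OCc1ccccc1)C(=O)[C@H](OC)C=C1C=C(OC)C(=O)C(OCc2ccccc2)=C1 | intermediate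
20 | (2R,3R)-6-(benzyloxy)-2-[3-(benzyloxy)-4-hydroxy-5-methoxyphenyl]-3,5,7-trimethoxychroman-4-one | COc1cc2c(c(OC)c1OCc1ccccc1)C(=O)[C@H](OC)[C@@H](c1cc(OCc3ccccc3)c(O)c(OC)c1)O2 | intermediate
21 | (2R,3R)-6-(benzyloxy)-2-[3-(benzyloxy)-4,5-dimethoxyphenyl]-3,5,7-trimethoxychroman-4-one | COc1cc2c(c(OC)c1OCc1ccccc1)C(=O)[C@H](OC)[C@@H](c1cc(OCc3ccccc3)c(OC)c(OC)c1)O2 | intermediate
22 | (2R,3R)-5,6-dihydroxy-2-(3-hydroxy-4,5-dimethoxyphenyl)-3,7-dimethoxychroman-4-one | COc1cc2c(c(O)c1O)C(=O)[C@H](OC)[C@@H](c1cc(O)c(OC)c(OC)c1)O2 | target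

Total step count: 14. Longest linear sequence: 10 steps (steps 5–14, from 7). The ring A branch (steps 1–4) joins at step 10.

Steps most likely to fail

1. Step 12.
- The quinone methide may lose the C3 proton faster than O1 captures it, which erases the only pre-set stereocentre.
- It may be intercepted by adventitious water or by a second molecule.
- The cyclised phenol may be oxidised a second time towards the flavone level.
- The fallback sets out from bromide 6 and aldehyde 9 and comes back to the route at 21. It forms O1–C2 by epoxide opening instead of oxidation.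
- Aryllithium 16, made from 6 as in step 10, is acylated with N-methoxy-N-methylacetamide to give the ring A acetophenone F1.
- Claisen–Schmidt condensation of this ketone with 9 (KOH, EtOH) gives the (E)-chalcone F2.
- Juliá–Colonna epoxidation (poly-L-leucine, urea·H2O2, DBU, THF) gives the (2R,3S)-epoxy ketone F3.
- HCl in MeOH removes both MOM groups, and the freed ring A phenol opens the epoxide at the benzylic carbon with inversion to give the trans-3-hydroxyflavanone F4.
- Me3SiCHN2 methylates the 4'-phenol to give the 3-hydroxy-4'-methyl ether F5, and Purdie methylation (MeI, Ag2O, CH2Cl2) of the 3-hydroxyl then gives 21.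

2. Step 14.
- Boron bound at O3' after debenzylation may promote loss of the crowded neighbouring 4'-methyl ether.
- Chelation to the C4 carbonyl and the 3-methoxy group may start cleavage of that ether.
- Lewis-acid ionisation of the benzylic C2–O1 bond may scramble C2.
- Benzyl cations that escape the trap may alkylate C8.
- The fallback sets out from 21 and comes back at 22. It separates the two tasks.
- Neutral hydrogenolysis (H2, Pd/C, EtOAc) removes both benzyl groups to give the 6,3'-dihydroxy-5-methyl ether F6.
- The single chelated 5-O-methyl group of this compound is then cleaved with AlCl3 in MeCN at rt, a chelation-controlled demethylation well suited to 6-hydroxy-3,5,7-trimethoxy flavonoids.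

3. Step 8.
- The crowded trioxygenated aryl group may lower the facial discrimination or the turnover of the catalyst, and the whole route inherits its enantiopurity from this step.
- The fallback sets out from aldehyde 9 and comes back at acid 13. It uses an auxiliary instead of a catalyst.
- NaBH4 in MeOH reduces 9 to the benzyl alcohol F7, and an Appel reaction (CBr4, PPh3, CH2Cl2, 0 °C) gives the benzyl bromide F8, which is used at once.
- (S)-4-Benzyl-1,3-oxazolidin-2-one is acylated with methoxyacetyl chloride (n-BuLi, THF, −78 °C) to give the methoxyacetyl imide F9.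
- Evans alkylation of its chelated Z enolate (NaN(SiMe3)2, THF, −78 °C) with the bromide takes place on the face opposite the auxiliary benzyl group and gives the (2R)-alkylated imide F10.
- LiOH/H2O2 in aqueous THF then releases 13.

Further compounds
F1 | step 12 | 1-[3-(benzyloxy)-2,4-dimethoxy-6-(methoxymethoxy)phenyl]ethan-1-one | CC(=O)c1c(OCOC)cc(OC)c(OCc2ccccc2)c1OC
F2 | step 12 | (E)-1-[3-(benzyloxy)-2,4-dimethoxy-6-(methoxymethoxy)phenyl]-3-[3-(benzyloxy)-5-methoxy-4-(methoxymethoxy)phenyl]prop-2-en-1-one | COCOc1cc(OC)c(OCc2ccccc2)c(OC)c1C(=O)/C=C/c1cc(OC)c(OCOC)c(OCc2ccccc2)c1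
F3 | step 12 | [3-(benzyloxy)-2,4-dimethoxy-6-(methoxymethoxy)phenyl]{(2R,3S)-3-[3-(benzyloxy)-5-methoxy-4-(methoxymethoxy)phenyl]oxiran-2-yl}methanone | COCOc1cc(OC)c(OCc2ccccc2)c(OC)c1C(=O)[C@@H]1O[C@H]1c1cc(OC)c(OCOC)c(OCc2ccccc2)c1
F4 | step 12 | (2R,3R)-6-(benzyloxy)-2-[3-(benzyloxy)-4-hydroxy-5-methoxyphenyl]-3-hydroxy-5,7-dimethoxychroman-4-one | COc1cc2c(c(OC)c1OCc1ccccc1)C(=O)[C@H](O)[C@@H](c1cc(OCc3ccccc3)c(O)c(OC)c1)O2
F5 | step 12 | (2R,3R)-6-(benzyloxy)-2-[3-(benzyloxy)-4,5-dimethoxyphenyl]-3-hydroxy-5,7-dimethoxychroman-4-one | COc1cc2c(c(OC)c1OCc1ccccc1)C(=O)[C@H](O)[C@@H](c1cc(OCc3ccccc3)c(OC)c(OC)c1)O2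
F6 | step 14 | (2R,3R)-6-hydroxy-2-(3-hydroxy-4,5-dimethoxyphenyl)-3,5,7-trimethoxychroman-4-one | COc1cc2c(c(OC)c1O)C(=O)[C@H](OC)[C@@H](c1cc(O)c(OC)c(OC)c1)O2
F7 | step 8 | [3-(benzyloxy)-5-methoxy-4-(methoxymethoxy)phenyl]methanol | COCOc1c(OC)cc(CO)cc1OCc1ccccc1
F8 | step 8 | 1-(benzyloxy)-5-(bromomethyl)-3-methoxy-2-(methoxymethoxy)benzene | COCOc1c(OC)cc(CBr)cc1OCc1ccccc1
F9 | step 8 | (4S)-4-benzyl-3-(methoxyacetyl)-1,3-oxazolidin-2-one | COCC(=O)N1[C@@H](Cc2ccccc2)COC1=O
F10 | step 8 | (4S)-4-benzyl-3-{(2R)-3-[3-(benzyloxy)-5-methoxy-4-(methoxymethoxy)phenyl]-2-methoxypropanoyl}-1,3-oxazolidin-2-one | O=C1OC[C@H](Cc2ccccc2)N1C(=O)[C@H](OC)Cc1cc(OC)c(OCOC)c(OCc2ccccc2)c1
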